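**Plan**

- Retrosynthesis: the three O-benzyl groups and a temporary carboxyl group on C3 are put back, then the C1–C2 bond of the cyclohexanone ring is cut so that C2 leaves as a CH2Br group on the α-carbon, contracting the tetralone to a 3-aryl-indan-1-one β-keto ester.
- The indanone is opened at the bond from C3 to the benzo carbon C3a (Nazarov) and at the exocyclic C=C (Knoevenagel), giving an aroylacetate from 2,3-dihydroxybenzoic acid and a naphthaldehyde from 5-methoxy-1-naphthol.
- Forward: the two arenes are joined by Knoevenagel condensation; the five-membered ketone ring closes first, onto the only free ortho carbon of the aroyl ring (para to the future C7 oxygen); the six-membered ketone ring then arises by insertion of one carbon from CH2Br2 between the carbonyl and the α-carbon.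
- Enabling feature: in the ring C1(=O)–C2–C3–C4–C4a–C8a, C2 is a bare CH2 beside the ketone, so taking it out leaves a five-membered aryl ketone whose α-carbon (future C3) can carry an ester and CH2Br, the array needed for a radical 1,2-acyl shift.
- Stereochemistry: the single stereocentre C4 (S) is set as C3 of the indanone by a ligand-controlled asymmetric Nazarov cyclisation and is never again a reacting centre; the centres at the ester carbon are temporary and vanish on decarboxylation.

Key step: step 10

Assumption: the sense of induction of the copper–bis(oxazoline) catalyst in step 8 cannot be assigned in advance for this substrate, so the ligand antipode that delivers the (3S)-indanone 14 is the one used.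

**Route**

Step 1
Reactants: 1 2,3-dihydroxybenzoic acid
Product: 2 benzyl 2,3-bis(benzyloxy)benzoate
Conditions: BnBr (3.5 equiv), K2CO3, DMF, 60 °C
Reagents that add atoms: benzyl bromide, BrCc1ccccc1
Why: Williamson alkylation of both phenoxides and of the carboxylate under carbonate in DMF should give the fully benzylated ester in one operation.

Step 2
Reactants: 2 benzyl 2,3-bis(benzyloxy)benzoate
Product: 3 2,3-bis(benzyloxy)benzoic acid
Conditions: NaOH, MeOH/THF/H2O, reflux; then 1 M HCl
Reagents that add atoms: sodium hydroxide, [Na+].[OH-]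
Why: Saponification cleaves only the benzyl ester, since aryl benzyl ethers are inert to hydroxide.

Step 3
Reactants: 3 2,3-bis(benzyloxy)benzoic acid; 4 potassium monomethyl malonate
Product: 7 methyl 3-[2,3-bis(benzyloxy)phenyl]-3-oxopropanoate, via acyl imidazolide 5 (not isolated), via aroylmalonic half ester 6 (not isolated)
Conditions: CDI, THF, rt; then 4, MgCl2, Et3N, THF/MeCN, rt to 50 °C; 1 M HCl
Reagents that add atoms: potassium monomethyl malonate (4), COC(=O)CC(=O)[O-].[K+]
Why: Masamune–Brooks homologation, in which the acyl imidazolide C-acylates the magnesium enolate of the malonate half ester and the adduct loses CO2 on acidification, should give the aroylacetate without self-condensation.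

Step 4
Reactants: 8 5-methoxy-1-naphthol
Product: 9 4-bromo-5-methoxynaphthalen-1-ol
Conditions: NBS (1.0 equiv), MeCN, −20 to 0 °C, dark
Reagents that add atoms: N-bromosuccinimide, O=C1CCC(=O)N1Br
Why: Electrophilic bromination in acetonitrile should go to the ring of the free hydroxyl group (the stronger donor) at its para α-position C4; it is placed before O-benzylation because two ether groups would no longer tell the two rings apart.

Step 5
Reactants: 9 4-bromo-5-methoxynaphthalen-1-ol
Product: 10 1-(benzyloxy)-4-bromo-5-methoxynaphthalene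
Conditions: BnBr, K2CO3, acetone, reflux
Reagents that add atoms: benzyl bromide, BrCc1ccccc1
Why: Williamson etherification of the naphthoxide protects the phenol for the organolithium, enolate and radical steps that follow.

Step 6
Reactants: 10 1-(benzyloxy)-4-bromo-5-methoxynaphthalene
Product: 12 4-(benzyloxy)-8-methoxynaphthalene-1-carbaldehyde, via naphthyllithium 11 (not isolated)
Conditions: n-BuLi, THF, −78 °C; DMF, −78 to 0 °C; 1 M HCl
Reagents that add atoms: N,N-dimethylformamide, CN(C)C=O
Why: Bromine–lithium exchange is faster than any deprotonation at −78 °C, the peri-methoxy group chelates the naphthyllithium, and Bouveault formylation with DMF gives the aldehyde on acidic work-up.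

Step 7
Reactants: 7 methyl 3-[2,3-bis(benzyloxy)phenyl]-3-oxopropanoate; 12 4-(benzyloxy)-8-methoxynaphthalene-1-carbaldehyde
Product: 13 methyl (2Z)-2-[2,3-bis(benzyloxy)benzoyl]-3-[4-(benzyloxy)-8-methoxynaphthalen-1-yl]prop-2-enoate
Conditions: piperidine (cat.), AcOH (cat.), toluene, reflux, Dean–Stark
Reagents that add atoms: none
Why: Knoevenagel condensation of the active methylene with the non-enolisable aldehyde is driven by azeotropic removal of water; the Z isomer is drawn, and the geometry is immaterial because both isomers interconvert under the Lewis acid of the next step.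

Step 8
Reactants: 13 methyl (2Z)-2-[2,3-bis(benzyloxy)benzoyl]-3-[4-(benzyloxy)-8-methoxynaphthalen-1-yl]prop-2-enoate
Product: 14 methyl (2R,3S)-6,7-bis(benzyloxy)-3-[4-(benzyloxy)-8-methoxynaphthalen-1-yl]-1-oxo-2,3-dihydro-1H-indene-2-carboxylate
Conditions: Cu(OTf)2 (10 mol %), Ph-box ligand (12 mol %), 4 Å MS, ClCH2CH2Cl, 50–80 °C
Reagents that add atoms: none
Why: Catalytic asymmetric Nazarov cyclisation, in which the copper–bis(oxazoline) complex chelates the β-keto ester and the 4π conrotatory closure onto the only free ortho carbon of the aroyl ring (para to the 3-benzyloxy group) proceeds in the sense fixed by the ligand, should set C3 as S, after which rearomatisation and protonation place the ester trans to the naphthyl group.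

Step 9
Reactants: 14 methyl (2R,3S)-6,7-bis(benzyloxy)-3-[4-(benzyloxy)-8-methoxynaphthalen-1-yl]-1-oxo-2,3-dihydro-1H-indene-2-carboxylate; 15 dibromomethane
Product: 16 methyl (2R,3S)-6,7-bis(benzyloxy)-3-[4-(benzyloxy)-8-methoxynaphthalen-1-yl]-2-(bromomethyl)-1-oxo-2,3-dihydro-1H-indene-2-carboxylate
Conditions: NaH (1.1 equiv), THF/DMPU, 0 °C; CH2Br2 (10 equiv), 0 to 45 °C
Reagents that add atoms: dibromomethane (15), BrCBr
Why: C-alkylation of the sodium enolate of the β-keto ester with excess dibromomethane is the usual entry to such ring-expansion substrates, and the electrophile should approach the enolate face away from the C3 naphthyl group so that CH2Br ends trans to it.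

Step 10
Reactants: 16 methyl (2R,3S)-6,7-bis(benzyloxy)-3-[4-(benzyloxy)-8-methoxynaphthalen-1-yl]-2-(bromomethyl)-1-oxo-2,3-dihydro-1H-indene-2-carboxylate
Product: 17 methyl (1S,2R)-5,6-bis(benzyloxy)-1-[4-(benzyloxy)-8-methoxynaphthalen-1-yl]-4-oxo-1,2,3,4-tetrahydronaphthalene-2-carboxylate
Conditions: Bu3SnH (1.3 equiv) and AIBN (0.2 equiv) by syringe pump, benzene (0.01 M), reflux
Reagents that add atoms: none
Why: Bu3Sn• abstracts bromine from 16 and the primary radical adds 3-exo-trig to the C1 carbonyl, giving a cyclopropyloxy radical that opens by β-scission of the old C1–C2 bond to the ring-expanded tertiary α-ester radical, which takes hydrogen from Bu3SnH. The closest known reaction is the Dowd–Beckwith one-carbon ring expansion of 2-(halomethyl) cyclic β-keto esters, benzo-fused 1-indanone cases included. The six-membered ketone ring is not closed by a direct cyclisation but by this transient 3-exo closure and reopening (a net 1,2-acyl shift), in which only the new C1–CH2 bond is made. The one new stereocentre, the ester carbon, should be set by hydrogen transfer to the face away from the adjacent naphthyl group (ester cis to naphthyl) and is temporary, whereas the naphthyl-bearing carbon is not a reacting centre and keeps its configuration. The step needs rearrangement to outrun simple reduction of the primary radical and fragmentation to go toward the ester carbon: slow hydride addition at high dilution, the aryl ketone acceptor and ester stabilisation of the product radical secure this, and the trans placing of the radical carbon and the naphthyl group keeps the radical away from the arene.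

Step 11
Reactants: 17 methyl (1S,2R)-5,6-bis(benzyloxy)-1-[4-(benzyloxy)-8-methoxynaphthalen-1-yl]-4-oxo-1,2,3,4-tetrahydronaphthalene-2-carboxylate
Product: 18 (1S,2R)-5,6-bis(benzyloxy)-1-[4-(benzyloxy)-8-methoxynaphthalen-1-yl]-4-oxo-1,2,3,4-tetrahydronaphthalene-2-carboxylic acid
Conditions: LiOH·H2O, THF/MeOH/H2O, 0 °C to rt, argon; then 1 M HCl
Reagents that add atoms: lithium hydroxide, [Li+].[OH-]
Why: Saponification of the methyl ester leaves the ketone and the benzyl ethers untouched, and any epimerisation at the ester carbon is harmless because that centre is removed in the next step.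

Step 12
Reactants: 18 (1S,2R)-5,6-bis(benzyloxy)-1-[4-(benzyloxy)-8-methoxynaphthalen-1-yl]-4-oxo-1,2,3,4-tetrahydronaphthalene-2-carboxylic acid
Product: 20 (4S)-7,8-bis(benzyloxy)-4-[4-(benzyloxy)-8-methoxynaphthalen-1-yl]-3,4-dihydronaphthalen-1(2H)-one, via Barton ester 19 (not isolated)
Conditions: 1-hydroxypyridine-2(1H)-thione, DCC, CH2Cl2, 0 °C to rt, dark; then t-BuSH (excess), hν (W lamp), rt
Reagents that add atoms: none
Why: Barton reductive decarboxylation, in which the O-acyl thiohydroxamate fragments under visible light to the secondary radical with loss of CO2 and excess thiol transfers hydrogen faster than a neophyl-type 1,2-shift of the neighbouring naphthyl group can occur, should remove the carboxyl group without touching C4.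

Step 13
Reactants: 20 (4S)-7,8-bis(benzyloxy)-4-[4-(benzyloxy)-8-methoxynaphthalen-1-yl]-3,4-dihydronaphthalen-1(2H)-one
Product: 21 (4S)-7,8-dihydroxy-4-(4-hydroxy-8-methoxynaphthalen-1-yl)-3,4-dihydronaphthalen-1(2H)-one
Conditions: H2 (1 atm), 10% Pd/C, EtOAc/MeOH, rt
Reagents that add atoms: none
Why: Hydrogenolysis of the three aryl benzyl ethers at atmospheric pressure should spare the aryl ketone (stopped when hydrogen uptake ends), the methyl ether and the diarylmethine stereocentre.

**Compound list**

1 | 2,3-dihydroxybenzoic acid | O=C(O)c1cccc(O)c1O | starting material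
2 | benzyl 2,3-bis(benzyloxy)benzoate | O=C(OCc1ccccc1)c1cccc(OCc2ccccc2)c1OCc1ccccc1 | intermediate
3 | 2,3-bis(benzyloxy)benzoic acid | O=C(O)c1cccc(OCc2ccccc2)c1OCc1ccccc1 | intermediate
4 | potassium monomethyl malonate | COC(=O)CC(=O)[O-].[K+] | starting material
5 | 1-[2,3-bis(benzyloxy)benzoyl]-1H-imidazole | O=C(c1cccc(OCc2ccccc2)c1OCc1ccccc1)n1ccnc1 | intermediate (not isolated)
6 | 2-[2,3-bis(benzyloxy)benzoyl]-3-methoxy-3-oxopropanoic acid (racemic; present as its magnesium chelate) | COC(=O)C(C(=O)O)C(=O)c1cccc(OCc2ccccc2)c1OCc1ccccc1 | intermediate (not isolated)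
7 | methyl 3-[2,3-bis(benzyloxy)phenyl]-3-oxopropanoate | COC(=O)CC(=O)c1cccc(OCc2ccccc2)c1OCc1ccccc1 | intermediate
8 | 5-methoxy-1-naphthol | COc1cccc2c(O)cccc12 | starting material
9 | 4-bromo-5-methoxynaphthalen-1-ol | COc1cccc2c(O)ccc(Br)c12 | intermediate
10 | 1-(benzyloxy)-4-bromo-5-methoxynaphthalene | COc1cccc2c(OCc3ccccc3)ccc(Br)c12 | intermediate
11 | [4-(benzyloxy)-8-methoxynaphthalen-1-yl]lithium | [Li]c1ccc(OCc2ccccc2)c2cccc(OC)c12 | intermediate (not isolated)
12 | 4-(benzyloxy)-8-methoxynaphthalene-1-carbaldehyde | O=Cc1ccc(OCc2ccccc2)c2cccc(OC)c12 | intermediate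
13 | methyl (2Z)-2-[2,3-bis(benzyloxy)benzoyl]-3-[4-(benzyloxy)-8-methoxynaphthalen-1-yl]prop-2-enoate | COC(=O)/C(C(=O)c1cccc(OCc2ccccc2)c1OCc1ccccc1)=C\c1ccc(OCc2ccccc2)c2cccc(OC)c12 | intermediate
14 | methyl (2R,3S)-6,7-bis(benzyloxy)-3-[4-(benzyloxy)-8-methoxynaphthalen-1-yl]-1-oxo-2,3-dihydro-1H-indene-2-carboxylate (ester trans to naphthyl) | COc1cccc2c(OCc5ccccc5)ccc([C@@H]3[C@@H](C(=O)OC)C(=O)c4c3ccc(OCc5ccccc5)c4OCc5ccccc5)c12 | intermediate
15 | dibromomethane | BrCBr | starting material
16 | methyl (2R,3S)-6,7-bis(benzyloxy)-3-[4-(benzyloxy)-8-methoxynaphthalen-1-yl]-2-(bromomethyl)-1-oxo-2,3-dihydro-1H-indene-2-carboxylate (bromomethyl trans to naphthyl) | COc1cccc2c(OCc5ccccc5)ccc([C@@H]3[C@](CBr)(C(=O)OC)C(=O)c4c3ccc(OCc5ccccc5)c4OCc5ccccc5)c12 | intermediate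
17 | methyl (1S,2R)-5,6-bis(benzyloxy)-1-[4-(benzyloxy)-8-methoxynaphthalen-1-yl]-4-oxo-1,2,3,4-tetrahydronaphthalene-2-carboxylate (ester cis to naphthyl) | COc1cccc2c(OCc5ccccc5)ccc([C@@H]3[C@H](C(=O)OC)CC(=O)c4c3ccc(OCc5ccccc5)c4OCc5ccccc5)c12 | intermediate
18 | (1S,2R)-5,6-bis(benzyloxy)-1-[4-(benzyloxy)-8-methoxynaphthalen-1-yl]-4-oxo-1,2,3,4-tetrahydronaphthalene-2-carboxylic acid | COc1cccc2c(OCc5ccccc5)ccc([C@@H]3[C@H](C(=O)O)CC(=O)c4c3ccc(OCc5ccccc5)c4OCc5ccccc5)c12 | intermediate
19 | 2-thioxopyridin-1(2H)-yl (1S,2R)-5,6-bis(benzyloxy)-1-[4-(benzyloxy)-8-methoxynaphthalen-1-yl]-4-oxo-1,2,3,4-tetrahydronaphthalene-2-carboxylate | COc1cccc2c(OCc5ccccc5)ccc([C@@H]3[C@H](C(=O)On6ccccc6=S)CC(=O)c4c3ccc(OCc5ccccc5)c4OCc5ccccc5)c12 | intermediate (not isolated)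
20 | (4S)-7,8-bis(benzyloxy)-4-[4-(benzyloxy)-8-methoxynaphthalen-1-yl]-3,4-dihydronaphthalen-1(2H)-one | COc1cccc2c(OCc5ccccc5)ccc([C@@H]3CCC(=O)c4c3ccc(OCc5ccccc5)c4OCc5ccccc5)c12 | intermediate
21 | (4S)-7,8-dihydroxy-4-(4-hydroxy-8-methoxynaphthalen-1-yl)-3,4-dihydronaphthalen-1(2H)-one | COc1cccc2c(O)ccc([C@@H]3CCC(=O)c4c3ccc(O)c4O)c12 | target

**Step count**

Total: 13 steps. Longest linear sequence: 10 steps (steps 1, 2, 3, 7, 8, 9, 10, 11, 12, 13; the naphthalene branch, steps 4, 5, 6, 7–13, is equally long).

**Steps most likely to fail**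

Step 8. The sense of conrotation may be poorly controlled on this hindered substrate, or ring closure may be slow because the alkoxynaphthyl group over-stabilises the cation. The fallback replaces catalyst control by auxiliary control, so that the stereoisomers become separable diastereomers. It sets out from acid 3, which is activated with CDI to imidazolide 5 and added to the lithium enolate of (4S)-3-acetyl-4-phenyl-1,3-oxazolidin-2-one (LiHMDS, THF, −78 °C) to give (4S)-3-{3-[2,3-bis(benzyloxy)phenyl]-3-oxopropanoyl}-4-phenyl-1,3-oxazolidin-2-one F1. Knoevenagel condensation with aldehyde 12 (piperidine, AcOH, toluene, reflux) should give (4S)-3-{(2Z)-2-[2,3-bis(benzyloxy)benzoyl]-3-[4-(benzyloxy)-8-methoxynaphthalen-1-yl]prop-2-enoyl}-4-phenyl-1,3-oxazolidin-2-one F2. Nazarov cyclisation with an achiral acid (Cu(OTf)2 or MeSO3H, CH2Cl2) should then give (4S)-3-{[(2R,3S)-6,7-bis(benzyloxy)-3-[4-(benzyloxy)-8-methoxynaphthalen-1-yl]-1-oxo-2,3-dihydro-1H-inden-2-yl]carbonyl}-4-phenyl-1,3-oxazolidin-2-one F3, purified from its diastereomer by chromatography or crystallisation. Methanolysis (MeOMgBr, MeOH/CH2Cl2, 0 °C) removes the auxiliary and comes back to the route at 14. The auxiliary antipode is chosen to lead to the (3S) series; the (4S) auxiliary is written.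

Step 9. The congested enolate may react at oxygen, may be bridged pairwise by the CH2 unit, or may not react at all. The fallback builds the same carbon in two polar steps with a smaller electrophile. It sets out from 14: aldol addition to formaldehyde (aq. HCHO, KHCO3, THF, rt) on the face away from the naphthyl group should give methyl (2R,3S)-6,7-bis(benzyloxy)-3-[4-(benzyloxy)-8-methoxynaphthalen-1-yl]-2-(hydroxymethyl)-1-oxo-2,3-dihydro-1H-indene-2-carboxylate F4. Appel bromination (CBr4, PPh3, CH2Cl2, 0 °C to rt) then comes back to the route at 16.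

Step 10. Hydrogen transfer to the primary radical before it adds to the carbonyl would give the 2-methyl indanone, and reversal of the 3-exo addition would slow the rearrangement further. The fallback makes the same C1–CH2 bond and the same ring expansion by a polar path. It sets out from 14, which is treated with a zinc carbenoid (Et2Zn, CH2I2, CH2Cl2, 0 °C to rt). The zinc enolate is methylenated, the resulting zinc cyclopropanolate across C1–C2 fragments to the ring-expanded zinc ester enolate, and protonation on work-up from the face away from the naphthyl group comes back to the route at 17, bypassing 16. This detour makes no compound outside the list (entry F0).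

**Further compounds**

F1 | step 8 | (4S)-3-{3-[2,3-bis(benzyloxy)phenyl]-3-oxopropanoyl}-4-phenyl-1,3-oxazolidin-2-one | O=C(CC(=O)N1C(=O)OC[C@@H]1c1ccccc1)c1cccc(OCc2ccccc2)c1OCc1ccccc1
F2 | step 8 | (4S)-3-{(2Z)-2-[2,3-bis(benzyloxy)benzoyl]-3-[4-(benzyloxy)-8-methoxynaphthalen-1-yl]prop-2-enoyl}-4-phenyl-1,3-oxazolidin-2-one | O=C(N1C(=O)OC[C@@H]1c1ccccc1)/C(C(=O)c1cccc(OCc2ccccc2)c1OCc1ccccc1)=C\c1ccc(OCc2ccccc2)c2cccc(OC)c12
F3 | step 8 | (4S)-3-{[(2R,3S)-6,7-bis(benzyloxy)-3-[4-(benzyloxy)-8-methoxynaphthalen-1-yl]-1-oxo-2,3-dihydro-1H-inden-2-yl]carbonyl}-4-phenyl-1,3-oxazolidin-2-one | COc1cccc2c(OCc5ccccc5)ccc([C@@H]3[C@@H](C(=O)N6C(=O)OC[C@@H]6c6ccccc6)C(=O)c4c3ccc(OCc5ccccc5)c4OCc5ccccc5)c12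
F4 | step 9 | methyl (2R,3S)-6,7-bis(benzyloxy)-3-[4-(benzyloxy)-8-methoxynaphthalen-1-yl]-2-(hydroxymethyl)-1-oxo-2,3-dihydro-1H-indene-2-carboxylate | COc1cccc2c(OCc5ccccc5)ccc([C@@H]3[C@](CO)(C(=O)OC)C(=O)c4c3ccc(OCc5ccccc5)c4OCc5ccccc5)c12
F0 | step 10 | none | none
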